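## Structural features

Compound 22 contains one ring only, a benzene ring (ring A) with a 1,3,4,5 pattern. It carries CO2H at C1, the free phenol at C4 para to it, and two unlike carbon chains at C3 and C5, both ortho to the phenol oxygen. The C3 chain is Ar–C1'H2–C2'H2–C3'H(CH3)–C4'(=O)–C5'H=C6'H–C7'(CH3)2OH, an (E)-γ-hydroxy enone. The C5 chain is the oxidised prenyl unit Ar–C1''H2–C2''H=C3''(CH3)–C4''H2OH with E geometry. C3' (R) is the only stereocentre, so no neighbouring centre can relay or shield it; a reagent must set it, and afterwards it only has to be kept. It is a tertiary C–H next to a ketone and can epimerise by enolisation. The enone is a Michael acceptor that does not tolerate hot hydroxide, and the ortho-allylic phenol with its allylic alcohol cyclises or ionises in acid. The real difficulty is twofold: two different chains must be placed unambiguously on the two ortho positions of a 4-hydroxybenzoic acid, and three carbonyl groups and three hydroxyl groups must be told apart while C3' is held. The key step uses the string O(phenol)–C4–C3–C1'–C2'–C3'–C4'. Bonding the oxygen to C4' draws a seven-membered aryl lactone, and deleting that oxygen leaves the six-membered ketone ring of a 2-methyl-1-tetralone in which C4' is bonded to C4. C1 is para to C4, so the site of the later carboxyl carbon can carry an oxygen donor while the ring is enlarged.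

## Logic of the disconnections

**22 from 21.** The bonds cut are the O–Si bond at the tertiary oxygen on C7' and the alkyl–O bond of the ester at C1. Both masks are silicon-based, so one fluoride treatment removes them. A simple alkyl ester para to a phenoxide would need hot hydroxide, which neither the enone nor C3' would survive. The skeleton is not simplified, but the endgame shrinks to one mild operation. The forward step must be short and cold enough to leave C3' untouched.

**21 from 15 and 19 (through 20).** The bond cut is C4'–C5', between the ketone carbonyl and the vinyl carbon. This splits off the whole C5'–C8' unit with its E geometry already fixed and does not touch C3'. The target is thereby reduced to an arene with one acyl donor. The forward step needs a vinyl metal that attacks the amide carbonyl of 15 and spares the aryl ester. The free phenol is therefore left in place, because its magnesium salt pushes electron density into the para ester and switches it off.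

**19 from 18, 18 from 16 (through 17).** The bonds cut are O–Si, then C–I and C–H across the former triple bond. The fragment falls back to a bulk alkynol. The forward step needs syn addition with the metal at the terminal carbon, which the quaternary carbinol carbon enforces.

**15 from 14, 14 from 12 and 13.** After adjusting the oxidation level at C4'', the C2''=C3'' double bond is cut. The trisubstituted olefin is thereby reduced to a plain allyl group and a four-carbon enal. The forward step must give the E isomer, and this is why the aldehyde oxidation level is used and not the alcohol.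

**12 from 11, 11 from 10.** The bond cut is C5–C1'', traced back to an O-allyl ether. The phenol oxygen itself delivers the allyl group, so no halogen or metal is needed on the ring. The forward step requires that only one ortho position be open; C3 carries the chain and C1 (para) carries the ester.

**10 from 9.** The bond cut is the one between C1 and the carboxyl carbon. The carboxyl group is replaced by an oxygen leaving group, which returns the para position to an oxygen function. The forward step is a carbonylation that must tolerate the free phenol, and the choice of alcohol fixes the final deprotection.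

**9 from 8.** The amide C4'–N bond is cut and C4' is rejoined to the phenol oxygen. The open chain and the phenol merge into one ring, and the two ring oxygens stay distinguishable because one is acylated. The forward step needs an amine reagent of low basicity so that C3' does not enolise.

**8 from 7, 7 from 6.** The bonds cut are O–S and then O–CH2Ph. These steps only exchange the group on the para oxygen. They must run under neutral or weakly basic conditions without any nucleophile that could open the lactone.

**6 from 5.** The aryl C–O bond is cut and the aryl carbon is returned to the carbonyl carbon. The seven-membered lactone contracts to a six-membered ketone of a readily available class. The forward step requires that the aryl carbon migrate and not the secondary carbon, and that the ketone not enolise meanwhile.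

**5 from 4.** The C–H bond at the stereocentre is replaced by a C–CO2allyl bond. The stereochemical problem thus becomes the face-selective protonation of an enolate bound to a chiral catalyst, and a racemic precursor suffices. The forward step depends on a ligand that controls that face.

**4 from 2 (through 3), 2 from 1.** The bonds cut are C2–CH3, C2–C(=O)O and O–CH2Ph. All three are made by enolate or phenoxide chemistry from 1. The only requirement is C- rather than O-alkylation of the stabilised enolate.

## Other disconnections considered

**Alternative 1:**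
- **Cut:** The aryl–C1' bond at C3 and the C4–O bond, the latter traced to a C–B bond.
- **Forward key step:** Three components are joined under Pd(OAc)2, a triarylphosphine, a strained bicyclic olefin as relay and Cs2CO3. They are the aryl iodide methyl 4-iodo-3-[(E)-4-(tert-butyldimethylsilyloxy)-3-methylbut-2-en-1-yl]benzoate A1, the primary iodide 1-{[(2R)-4-iodo-2-methylbutoxy]methyl}-4-methoxybenzene A2 and a diboron ester. The sequence is oxidative addition, insertion of the relay olefin, C–H palladation at the one free ortho position, alkylation through tetravalent palladium, loss of the relay and ipso borylation. It should give methyl 3-[(E)-4-(tert-butyldimethylsilyloxy)-3-methylbut-2-en-1-yl]-5-[(3R)-4-(4-methoxybenzyloxy)-3-methylbutyl]-4-(pinacolboryl)benzoate A3.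
- **In favour:** The carboxyl carbon is present from the start, so steps 5, 6 and 8 of the chosen plan have no counterpart; here the alternative is the better one. The stereocentre comes from the chiral pool and sits next to an ether carbon, not a carbonyl, so it is safer during the key step than in 5; this too is better. A1 has the single ortho substituent that this relay chemistry prefers.
- **Against:** Termination by borylation at a carbon flanked by two alkyl groups is the least developed ending of the cascade. Direct borylation of A1 or A2 can begin before the relay does. The nearby trisubstituted olefin with its allylic silyl ether offers the metal other exits. A1 itself needs the same allylation, metathesis, reduction and silylation as the chosen plan, so the two are equal on that arm. After A3 the route still needs C–B oxidation, ether cleavage, oxidation to an α-chiral aldehyde, vinyl addition, oxidation and hydrolysis of a methyl 4-hydroxybenzoate beside the enone, and this last step is a real weakness.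
- **Comparison:** On structure, both plans solve the same unsymmetrical ortho pattern. On mechanism, a multicomponent catalytic cascade with several off-cycle paths stands against a stoichiometric shift of one bond with only two possible migrating groups. On step economy the alternative is more convergent and probably shorter in its longest line.

**Alternative 2:**
- **Cut:** Two ring bonds, so ring A itself is built.
- **Forward key step:** The pyrone methyl 3-allyl-2-oxo-2H-pyran-5-carboxylate A4 (diene) and the ynol ether triisopropyl{[(5R)-6-(4-methoxybenzyloxy)-5-methylhex-1-yn-1-yl]oxy}silane A5 (dienophile) combine in an inverse-demand [4+2] cycloaddition. Decarboxylative cycloreversion follows and should give methyl 3-allyl-5-[(3R)-4-(4-methoxybenzyloxy)-3-methylbutyl]-4-(triisopropylsilyloxy)benzoate A6.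
- **In favour:** The polarity is matched, because the nucleophilic alkyl-bearing alkyne carbon meets C6 of the pyrone, so the substitution pattern follows from the mechanism. The phenol arrives protected and the ester is already in place, which is better than the oxygen-to-carbon exchange of the chosen plan. The stereocentre is again remote from any carbonyl.
- **Against:** A5 belongs to a delicate, moisture-sensitive class that needs several steps from a chiral C4 unit. A4 is not an article of commerce and has to be made by substitution at C3 of a halogenated pyrone. Both new ring bonds form at substituted carbons, so a high temperature is likely. The allyl group of A6 still needs metathesis and reduction, where the plans are equal. The chain end still needs deprotection, oxidation, vinyl addition and oxidation through an epimerisable aldehyde, and the methyl ester again ends in a basic hydrolysis.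
- **Comparison:** On structure, a cheap benzene ring is built here and bought in the chosen plan. On mechanism, regiocontrol is as well founded as the migratory preference in step 4. On step economy the longest line would be comparable or slightly shorter, but two non-trivial fragments raise the total count.

**Alternative 3:**
- **Cut:** The two ring bonds between the chain-bearing carbons C3 and C5 and the CH carbons C2 and C6.
- **Forward key step:** The open-chain ketone (2E,10R)-1-(tert-butyldimethylsilyloxy)-11-(4-methoxybenzyloxy)-2,10-dimethylundec-2-en-6-one A7 condenses through both α-methylene carbons with methyl 2-formyl-3-oxopropanoate A8 under base. After twofold dehydration and tautomerisation it should give methyl 3-[(E)-4-(tert-butyldimethylsilyloxy)-3-methylbut-2-en-1-yl]-4-hydroxy-5-[(3R)-4-(4-methoxybenzyloxy)-3-methylbutyl]benzoate A9.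
- **In favour:** The electrophile is symmetrical, so there is no regiochemical question at all, which is better than any other plan. Phenol, ester and both arms appear in one operation. The stereocentre is far from the reacting carbonyl.
- **Against:** A7 carries the full length of both chains and has to be assembled first, so the work is moved and not saved. Both nucleophilic carbons are substituted methylenes, whereas annulations of this type are best established with small ketones and more strongly activated dialdehydes. A8 is prone to deformylation and ester hydrolysis in aqueous base. Self-condensation of A7 competes. The later chain-end operations and the methyl ester hydrolysis are the same burdens as in the other two alternatives.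
- **Comparison:** On structure, the ring is made last and the chains first, the reverse of the chosen plan. On mechanism, a sequence of reversible aldol steps under strong base is harder to steer than one irreversible migration. On step economy the key step is very productive, but the overall count should be similar once A7 is included.

Key step: step 4

Assumption: (R)-t-Bu-PHOX is written in step 3 on the assumption that it delivers the R ketone; if the sense of induction is opposite for this substrate, the equally available S ligand is used and nothing else changes.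

## Route

Step 1
Reactants: 1 6-hydroxy-3,4-dihydronaphthalen-1(2H)-one
Product: 2 6-(benzyloxy)-3,4-dihydronaphthalen-1(2H)-one
Conditions: BnBr, K2CO3, DMF, rt → 50 °C
Reagents that add atoms: benzyl bromide BrCc1ccccc1
Why: Williamson ether synthesis on an acidic, ketone-conjugated phenol. The benzyl ether is the para donor needed in step 4 and can later be removed by neutral hydrogenolysis, which a methyl ether would not allow beside an aryl lactone.

Step 2
Reactants: 2 6-(benzyloxy)-3,4-dihydronaphthalen-1(2H)-one
Product: 4 allyl (±)-6-(benzyloxy)-2-methyl-1-oxo-1,2,3,4-tetrahydronaphthalene-2-carboxylate, via unmethylated allyl β-keto ester 3 (not isolated)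
Conditions: NaH, diallyl carbonate, THF, 60 °C; then MeI, rt
Reagents that add atoms: diallyl carbonate C=CCOC(=O)OCC=C; iodomethane IC
Why: Claisen-type C-acylation of the ketone enolate with a dialkyl carbonate is pulled forward by deprotonation of 3, and the stabilised sodium enolate is then C-methylated in the same flask. The quaternary centre is racemic on purpose because it is erased in step 3.

Step 3
Reactants: 4 allyl (±)-6-(benzyloxy)-2-methyl-1-oxo-1,2,3,4-tetrahydronaphthalene-2-carboxylate
Product: 5 (R)-6-(benzyloxy)-2-methyl-3,4-dihydronaphthalen-1(2H)-one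
Conditions: Pd(OAc)2 (cat.), (R)-t-Bu-PHOX (cat.), HCO2H, 4 Å molecular sieves, 1,4-dioxane, 40 °C
Reagents that add atoms: none
Why: Palladium-catalysed enantioselective decarboxylative protonation: zerovalent palladium ionises the allyl ester, the carboxylate loses its CO2 unit, and the enolate held by the chiral P,N-ligated metal is protonated on one face while formate reduces the allyl unit. Both enantiomers of 4 converge on one enolate, so the ligand alone sets C2, and 2-methyl-1-tetralone β-keto esters are the standard substrate class of this reaction.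

Step 4
Reactants: 5 (R)-6-(benzyloxy)-2-methyl-3,4-dihydronaphthalen-1(2H)-one
Product: 6 (R)-7-(benzyloxy)-3-methyl-4,5-dihydro-1-benzoxepin-2(3H)-one
Conditions: mCPBA, CH2Cl2, 0 °C → rt, dark; aq. Na2S2O3/NaHCO3 wash
Reagents that add atoms: 3-chloroperoxybenzoic acid O=C(OO)c1cccc(Cl)c1
Why: Baeyer–Villiger oxidation. The peracid adds to the C1 carbonyl to give the tetrahedral Criegee adduct, and the group that lies antiperiplanar to the O–O bond and best carries positive charge shifts from carbon to oxygen as 3-chlorobenzoate leaves. The closest known reaction type is the peracid ring expansion of 1-tetralones to 4,5-dihydro-1-benzoxepin-2(3H)-ones, which runs with aryl migration. The seven-membered ring is not made by cyclisation: the six-membered ketone ring is enlarged by one atom through insertion of oxygen into the C1–C8a bond, which creates the aryl C–O bond of the later phenol. No stereocentre is formed; C2 is not part of the migrating bond, keeps its R configuration and becomes C3 of 6. The selectivity needed is migration of the aryl carbon C8a over the secondary carbon C2, two groups of similar intrinsic aptitude, and the benzyloxy group at C6, para to C8a, stabilises the charge on the migrating ring and decides the matter. No strong acid is added, so the only acid present is the weak carboxylic acid and enolisation of unreacted 5 should stay slow. The product is an aryl ester, so one ring oxygen is masked and the acyl carbon is activated for step 7.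

Step 5
Reactants: 6 (R)-7-(benzyloxy)-3-methyl-4,5-dihydro-1-benzoxepin-2(3H)-one
Product: 7 (R)-7-hydroxy-3-methyl-4,5-dihydro-1-benzoxepin-2(3H)-one
Conditions: H2 (1 atm), Pd/C, EtOAc, rt
Reagents that add atoms: none
Why: Hydrogenolysis of a benzyl aryl ether under neutral conditions; ethyl acetate is chosen because an alcohol solvent could open the aryl lactone. Only the para oxygen is freed, since the other one is still acylated.

Step 6
Reactants: 7 (R)-7-hydroxy-3-methyl-4,5-dihydro-1-benzoxepin-2(3H)-one
Product: 8 (R)-3-methyl-2-oxo-2,3,4,5-tetrahydro-1-benzoxepin-7-yl trifluoromethanesulfonate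
Conditions: Tf2O, pyridine, CH2Cl2, −10 → 0 °C
Reagents that add atoms: trifluoromethanesulfonic anhydride O=S(=O)(OS(=O)(=O)C(F)(F)F)C(F)(F)F
Why: O-sulfonylation of the only free phenol turns the spent donor into a leaving group for palladium. Cold pyridine is too weak a base to enolise the lactone.

Step 7
Reactants: 8 (R)-3-methyl-2-oxo-2,3,4,5-tetrahydro-1-benzoxepin-7-yl trifluoromethanesulfonate
Product: 9 4-hydroxy-3-{(3R)-4-[methoxy(methyl)amino]-3-methyl-4-oxobutyl}phenyl trifluoromethanesulfonate
Conditions: MeNH(OMe)·HCl, AlMe3, CH2Cl2, 0 °C → rt; dilute HCl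
Reagents that add atoms: N,O-dimethylhydroxylamine hydrochloride CNOC.Cl
Why: Aluminium-amide aminolysis of an ester, made easy here by the phenoxide leaving group; it frees the C4 phenol and stores the acyl carbon as an N-methoxy-N-methyl amide. The aluminium amide is weakly basic, so C3' is not enolised, and the aryl triflate is inert to AlMe3 without a transition metal.

Step 8
Reactants: 9 4-hydroxy-3-{(3R)-4-[methoxy(methyl)amino]-3-methyl-4-oxobutyl}phenyl trifluoromethanesulfonate
Product: 10 2-(trimethylsilyl)ethyl 4-hydroxy-3-{(3R)-4-[methoxy(methyl)amino]-3-methyl-4-oxobutyl}benzoate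
Conditions: Pd(OAc)2 (cat.), dppp (cat.), CO (1 atm), Me3SiCH2CH2OH (large excess), Et3N, DMF, 70 °C
Reagents that add atoms: carbon monoxide [C-]#[O+]; 2-(trimethylsilyl)ethanol C[Si](C)(C)CCO
Why: Palladium-catalysed alkoxycarbonylation of an aryl triflate (oxidative addition, CO insertion, alcoholysis), a reaction that tolerates free phenols when the alcohol is in large excess and outruns the phenol for the acyl-palladium species. The β-silyl ester is chosen so that the acid can be released by fluoride at the end and not by hydroxide.

Step 9
Reactants: 10 2-(trimethylsilyl)ethyl 4-hydroxy-3-{(3R)-4-[methoxy(methyl)amino]-3-methyl-4-oxobutyl}benzoate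
Product: 11 2-(trimethylsilyl)ethyl 4-(allyloxy)-3-{(3R)-4-[methoxy(methyl)amino]-3-methyl-4-oxobutyl}benzoate
Conditions: allyl bromide, K2CO3, acetone, reflux
Reagents that add atoms: allyl bromide C=CCBr
Why: Williamson ether synthesis; the phenol para to the ester is the only acidic site and the amide and ester are inert to carbonate.

Step 10
Reactants: 11 2-(trimethylsilyl)ethyl 4-(allyloxy)-3-{(3R)-4-[methoxy(methyl)amino]-3-methyl-4-oxobutyl}benzoate
Product: 12 2-(trimethylsilyl)ethyl 3-allyl-4-hydroxy-5-{(3R)-4-[methoxy(methyl)amino]-3-methyl-4-oxobutyl}benzoate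
Conditions: N,N-diethylaniline, 200 °C
Reagents that add atoms: none
Why: Aromatic Claisen rearrangement, a [3,3] shift followed by tautomerisation. Only one ortho position bears hydrogen and the para position is blocked, so a shift to the substituted ortho carbon can only revert and a single isomer is expected; the amide α-C–H is far too weakly acidic to epimerise under these neutral conditions.

Step 11
Reactants: 12 2-(trimethylsilyl)ethyl 3-allyl-4-hydroxy-5-{(3R)-4-[methoxy(methyl)amino]-3-methyl-4-oxobutyl}benzoate; 13 methacrolein
Product: 14 2-(trimethylsilyl)ethyl 4-hydroxy-3-{(3R)-4-[methoxy(methyl)amino]-3-methyl-4-oxobutyl}-5-[(2E)-3-methyl-4-oxobut-2-en-1-yl]benzoate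
Conditions: 13 (excess), second-generation Hoveyda–Grubbs catalyst (cat.), 1,4-benzoquinone (cat.), CH2Cl2, 40 °C
Reagents that add atoms: none
Why: Olefin cross-metathesis between a reactive terminal allyl arene and a 1,1-disubstituted, electron-poor partner that does not homodimerise. The trisubstituted enal forms under thermodynamic control with the formyl group trans to the benzylic chain (E), and the quinone intercepts ruthenium hydrides that would move the double bond into conjugation.

Step 12
Reactants: 14 2-(trimethylsilyl)ethyl 4-hydroxy-3-{(3R)-4-[methoxy(methyl)amino]-3-methyl-4-oxobutyl}-5-[(2E)-3-methyl-4-oxobut-2-en-1-yl]benzoate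
Product: 15 2-(trimethylsilyl)ethyl 4-hydroxy-3-[(2E)-4-hydroxy-3-methylbut-2-en-1-yl]-5-{(3R)-4-[methoxy(methyl)amino]-3-methyl-4-oxobutyl}benzoate
Conditions: NaBH4, CeCl3·7H2O, MeOH, −20 → 0 °C
Reagents that add atoms: none
Why: Luche 1,2-reduction of the enal; ester and amide are not touched by borohydride at this temperature and the olefin geometry is retained. The reduction is placed before the enone exists, so no aldehyde-versus-ketone problem arises.

Step 13
Reactants: 16 2-methylbut-3-yn-2-ol
Product: 18 (E)-4-iodo-2-methylbut-3-en-2-ol, via (E)-vinylstannane 17 (not isolated)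
Conditions: Bu3SnH, PdCl2(PPh3)2 (cat.), THF, 0 °C → rt; then I2, 0 °C
Reagents that add atoms: iodine [I][I]
Why: Palladium-catalysed hydrostannation is a syn addition, and the quaternary carbinol carbon directs tin to the terminal carbon, giving the E stannane. Iododestannylation proceeds with retention of geometry.

Step 14
Reactants: 18 (E)-4-iodo-2-methylbut-3-en-2-ol
Product: 19 triethyl{[(3E)-4-iodo-2-methylbut-3-en-2-yl]oxy}silane
Conditions: TESOTf, 2,6-lutidine, CH2Cl2, 0 °C
Reagents that add atoms: triethylsilyl trifluoromethanesulfonate CC[Si](CC)(CC)OS(=O)(=O)C(F)(F)F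
Why: Silylation of a tertiary alcohol needs the silyl triflate. The ether removes the acidic proton before metalation and falls in the same fluoride step as the ester.

Step 15
Reactants: 15 2-(trimethylsilyl)ethyl 4-hydroxy-3-[(2E)-4-hydroxy-3-methylbut-2-en-1-yl]-5-{(3R)-4-[methoxy(methyl)amino]-3-methyl-4-oxobutyl}benzoate; 19 triethyl{[(3E)-4-iodo-2-methylbut-3-en-2-yl]oxy}silane
Product: 21 2-(trimethylsilyl)ethyl 3-{(3R,5E)-3,7-dimethyl-4-oxo-7-[(triethylsilyl)oxy]oct-5-en-1-yl}-4-hydroxy-5-[(2E)-4-hydroxy-3-methylbut-2-en-1-yl]benzoate, via vinylmagnesium chloride 20 (not isolated)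
Conditions: 19 (slight excess over the exchange reagent), i-PrMgCl·LiCl, THF, 0 °C → rt (gives 20); 15, i-PrMgCl (2 equiv), THF, −20 °C; then 20, −20 → 0 °C; cold aq. NH4Cl
Reagents that add atoms: none
Why: Weinreb ketone synthesis with an alkenyl Grignard reagent made by iodine–magnesium exchange with retention of the E geometry; the chelated tetrahedral adduct stops at the ketone level and shields C3' until the quench. Prior deprotonation turns the phenol into a magnesium phenoxide whose donation into the para ester makes that carbonyl far less electrophilic than the amide, so no hydroxyl protecting group is needed. The bulky C7' substituent hinders conjugate addition of the released amine on work-up.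

Step 16
Reactants: 21 2-(trimethylsilyl)ethyl 3-{(3R,5E)-3,7-dimethyl-4-oxo-7-[(triethylsilyl)oxy]oct-5-en-1-yl}-4-hydroxy-5-[(2E)-4-hydroxy-3-methylbut-2-en-1-yl]benzoate
Product: 22 4-hydroxy-3-[(3R,5E)-7-hydroxy-3,7-dimethyl-4-oxooct-5-en-1-yl]-5-[(2E)-4-hydroxy-3-methylbut-2-en-1-yl]benzoic acid
Conditions: TBAF, THF, 0 °C → rt; dilute HCl to pH 4
Reagents that add atoms: none
Why: Fluoride attacks both silicon atoms: the triethylsilyl ether is cleaved and the β-silylethyl ester fragments to the carboxylate. The acidic phenol buffers the medium, and the mild acidification avoids acid-induced cyclisation of the ortho-allylic phenol.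

## Compound list

1 | 6-hydroxy-3,4-dihydronaphthalen-1(2H)-one | O=C1CCCc2cc(O)ccc21 | starting material
2 | 6-(benzyloxy)-3,4-dihydronaphthalen-1(2H)-one | O=C1CCCc2cc(OCc3ccccc3)ccc21 | intermediate
3 | allyl 6-(benzyloxy)-1-oxo-1,2,3,4-tetrahydronaphthalene-2-carboxylate (present as its sodium enolate, not isolated) | O=C1c2ccc(OCc3ccccc3)cc2CCC1C(=O)OCC=C | intermediate
4 | allyl (±)-6-(benzyloxy)-2-methyl-1-oxo-1,2,3,4-tetrahydronaphthalene-2-carboxylate | O=C1c2ccc(OCc3ccccc3)cc2CCC1(C)C(=O)OCC=C | intermediate
5 | (R)-6-(benzyloxy)-2-methyl-3,4-dihydronaphthalen-1(2H)-one | O=C1c2ccc(OCc3ccccc3)cc2CC[C@H]1C | intermediate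
6 | (R)-7-(benzyloxy)-3-methyl-4,5-dihydro-1-benzoxepin-2(3H)-one | O=C1Oc2ccc(OCc3ccccc3)cc2CC[C@H]1C | intermediate
7 | (R)-7-hydroxy-3-methyl-4,5-dihydro-1-benzoxepin-2(3H)-one | O=C1Oc2ccc(O)cc2CC[C@H]1C | intermediate
8 | (R)-3-methyl-2-oxo-2,3,4,5-tetrahydro-1-benzoxepin-7-yl trifluoromethanesulfonate | O=C1Oc2ccc(OS(=O)(=O)C(F)(F)F)cc2CC[C@H]1C | intermediate
9 | 4-hydroxy-3-{(3R)-4-[methoxy(methyl)amino]-3-methyl-4-oxobutyl}phenyl trifluoromethanesulfonate | Oc1ccc(OS(=O)(=O)C(F)(F)F)cc1CC[C@@H](C)C(=O)N(C)OC | intermediate
10 | 2-(trimethylsilyl)ethyl 4-hydroxy-3-{(3R)-4-[methoxy(methyl)amino]-3-methyl-4-oxobutyl}benzoate | C[Si](C)(C)CCOC(=O)c1ccc(O)c(CC[C@@H](C)C(=O)N(C)OC)c1 | intermediate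
11 | 2-(trimethylsilyl)ethyl 4-(allyloxy)-3-{(3R)-4-[methoxy(methyl)amino]-3-methyl-4-oxobutyl}benzoate | C[Si](C)(C)CCOC(=O)c1ccc(OCC=C)c(CC[C@@H](C)C(=O)N(C)OC)c1 | intermediate
12 | 2-(trimethylsilyl)ethyl 3-allyl-4-hydroxy-5-{(3R)-4-[methoxy(methyl)amino]-3-methyl-4-oxobutyl}benzoate | C[Si](C)(C)CCOC(=O)c1cc(CC=C)c(O)c(CC[C@@H](C)C(=O)N(C)OC)c1 | intermediate
13 | methacrolein (2-methylprop-2-enal) | CC(=C)C=O | starting material
14 | 2-(trimethylsilyl)ethyl 4-hydroxy-3-{(3R)-4-[methoxy(methyl)amino]-3-methyl-4-oxobutyl}-5-[(2E)-3-methyl-4-oxobut-2-en-1-yl]benzoate | C/C(=C\Cc1cc(C(=O)OCC[Si](C)(C)C)cc(CC[C@@H](C)C(=O)N(C)OC)c1O)C=O | intermediate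
15 | 2-(trimethylsilyl)ethyl 4-hydroxy-3-[(2E)-4-hydroxy-3-methylbut-2-en-1-yl]-5-{(3R)-4-[methoxy(methyl)amino]-3-methyl-4-oxobutyl}benzoate | C/C(=C\Cc1cc(C(=O)OCC[Si](C)(C)C)cc(CC[C@@H](C)C(=O)N(C)OC)c1O)CO | intermediate
16 | 2-methylbut-3-yn-2-ol | CC(C)(O)C#C | starting material
17 | (E)-2-methyl-4-(tributylstannyl)but-3-en-2-ol (not isolated) | CCCC[Sn](CCCC)(CCCC)/C=C/C(C)(C)O | intermediate
18 | (E)-4-iodo-2-methylbut-3-en-2-ol | CC(C)(O)/C=C/I | intermediate
19 | triethyl{[(3E)-4-iodo-2-methylbut-3-en-2-yl]oxy}silane | CC[Si](CC)(CC)OC(C)(C)/C=C/I | intermediate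
20 | {(1E)-3-methyl-3-[(triethylsilyl)oxy]but-1-en-1-yl}magnesium chloride (not isolated) | CC[Si](CC)(CC)OC(C)(C)/C=C/[Mg]Cl | intermediate
21 | 2-(trimethylsilyl)ethyl 3-{(3R,5E)-3,7-dimethyl-4-oxo-7-[(triethylsilyl)oxy]oct-5-en-1-yl}-4-hydroxy-5-[(2E)-4-hydroxy-3-methylbut-2-en-1-yl]benzoate | C/C(=C\Cc1cc(C(=O)OCC[Si](C)(C)C)cc(CC[C@@H](C)C(=O)/C=C/C(C)(C)O[Si](CC)(CC)CC)c1O)CO | intermediate
22 | 4-hydroxy-3-[(3R,5E)-7-hydroxy-3,7-dimethyl-4-oxooct-5-en-1-yl]-5-[(2E)-4-hydroxy-3-methylbut-2-en-1-yl]benzoic acid | C/C(=C\Cc1cc(C(=O)O)cc(CC[C@@H](C)C(=O)/C=C/C(C)(C)O)c1O)CO | target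

## Step count and least certain steps

Total number of steps: 16. Longest linear sequence: 14 steps (steps 1–12, 15 and 16); steps 13 and 14 form the side branch.

**Step 4 (key step).**
- **What may go wrong:** The para donor that secures aryl migration also makes the carbonyl a poor acceptor for the peracid, so the addition may be slow. Long contact with carboxylic acid invites enolisation of unreacted ketone and thus erosion of the configuration at C2. Some leakage through migration of the secondary carbon is also possible. A strong acid co-catalyst would speed the oxidation but cannot be used freely, for the same stereochemical reason.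
- **Fallback, from 2 back to 9:** The ring expansion is placed before the stereocentre.
  - Oxidation of 2 with mCPBA and CF3CO2H is harmless here, because no stereocentre exists and only a primary carbon competes. It gives 7-(benzyloxy)-4,5-dihydro-1-benzoxepin-2(3H)-one F1.
  - The lithium salt of (R)-4-benzyloxazolidin-2-one opens the aryl lactone, and TBSCl traps the phenoxide in the same flask, which makes the opening irreversible. The product is (R)-4-benzyl-3-{4-[5-(benzyloxy)-2-(tert-butyldimethylsilyloxy)phenyl]butanoyl}oxazolidin-2-one F2.
  - Evans methylation (NaHMDS, MeI, −78 °C) on the face away from the benzyl group gives (R)-4-benzyl-3-{(2R)-4-[5-(benzyloxy)-2-(tert-butyldimethylsilyloxy)phenyl]-2-methylbutanoyl}oxazolidin-2-one F3.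
  - AlMe3 and MeNH(OMe)·HCl exchange the auxiliary to give (2R)-4-[5-(benzyloxy)-2-(tert-butyldimethylsilyloxy)phenyl]-N-methoxy-N,2-dimethylbutanamide F4.
  - Hydrogenolysis (H2, Pd/C) gives (2R)-4-[2-(tert-butyldimethylsilyloxy)-5-hydroxyphenyl]-N-methoxy-N,2-dimethylbutanamide F5.
  - Tf2O and pyridine give 4-(tert-butyldimethylsilyloxy)-3-{(3R)-4-[methoxy(methyl)amino]-3-methyl-4-oxobutyl}phenyl trifluoromethanesulfonate F6.
  - HF·pyridine frees the phenol and returns 9.

**Step 15.**
- **What may go wrong:** Some addition to the aryl ester may occur despite the phenoxide effect. Incomplete iodine–magnesium exchange would leave isopropyl Grignard reagent free to attack the amide. The doubly deprotonated substrate may be poorly soluble. The released amine may add in a conjugate sense during the quench.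
- **Fallback, from 15 back to 22:** Organometallic acyl substitution is replaced by amide-selective reduction and an aldehyde-selective coupling.
  - TBSOTf and 2,6-lutidine give 2-(trimethylsilyl)ethyl 4-(tert-butyldimethylsilyloxy)-3-[(2E)-4-(tert-butyldimethylsilyloxy)-3-methylbut-2-en-1-yl]-5-{(3R)-4-[methoxy(methyl)amino]-3-methyl-4-oxobutyl}benzoate F7.
  - Cp2Zr(H)Cl in THF reduces the amide but not the ester, giving 2-(trimethylsilyl)ethyl 4-(tert-butyldimethylsilyloxy)-3-[(2E)-4-(tert-butyldimethylsilyloxy)-3-methylbut-2-en-1-yl]-5-[(3R)-3-methyl-4-oxobutyl]benzoate F8.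
  - Nozaki–Hiyama–Kishi coupling with 19 (CrCl2, NiCl2 cat., DMF) gives, as a mixture of carbinol epimers, 2-(trimethylsilyl)ethyl 4-(tert-butyldimethylsilyloxy)-3-[(2E)-4-(tert-butyldimethylsilyloxy)-3-methylbut-2-en-1-yl]-5-{(3R,5E)-4-hydroxy-3,7-dimethyl-7-[(triethylsilyl)oxy]oct-5-en-1-yl}benzoate F9.
  - Dess–Martin periodinane with NaHCO3 gives 2-(trimethylsilyl)ethyl 4-(tert-butyldimethylsilyloxy)-3-[(2E)-4-(tert-butyldimethylsilyloxy)-3-methylbut-2-en-1-yl]-5-{(3R,5E)-3,7-dimethyl-4-oxo-7-[(triethylsilyl)oxy]oct-5-en-1-yl}benzoate F10.
  - TBAF removes all four silicon groups and gives 22.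

**Step 16.**
- **What may go wrong:** Basic fluoride may epimerise C3', because the ketone is now present. The fragmentation of the β-silyl ester may also be slow, because the leaving carboxylate is para to a phenoxide, and this lengthens the exposure.
- **Fallback, from 15 back to 22:** The order is changed so that fluoride never meets the enone.
  - TBAF on 15, whose amide α-C–H is not at risk, gives 4-hydroxy-3-[(2E)-4-hydroxy-3-methylbut-2-en-1-yl]-5-{(3R)-4-[methoxy(methyl)amino]-3-methyl-4-oxobutyl}benzoic acid F11.
  - Threefold deprotonation with i-PrMgCl and addition of 20, to which a carboxylate is inert, gives 3-{(3R,5E)-3,7-dimethyl-4-oxo-7-[(triethylsilyl)oxy]oct-5-en-1-yl}-4-hydroxy-5-[(2E)-4-hydroxy-3-methylbut-2-en-1-yl]benzoic acid F12.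
  - HF·pyridine buffered with pyridine in THF at 0 °C removes the last silyl group and gives 22.

**Step 3.**
- **What may go wrong:** Facial selectivity in the protonation may be insufficient, because the outcome depends on a heterogeneous mixture with molecular sieves. Some loss of the benzyl group may occur if palladium black forms in the presence of formic acid.
- **Fallback, from 2 back to 5:** An auxiliary-controlled alkylation replaces the catalytic protonation.
  - Condensation of 2 with (S)-1-amino-2-(methoxymethyl)pyrrolidine gives the hydrazone (S,E)-N-[6-(benzyloxy)-3,4-dihydronaphthalen-1(2H)-ylidene]-2-(methoxymethyl)pyrrolidin-1-amine F13.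
  - LDA and then MeI at low temperature methylate the chelated azaenolate on its open face. By analogy with cyclohexanone-type hydrazones of the same auxiliary, this should give the R centre in (S)-N-[(2R,E)-6-(benzyloxy)-2-methyl-3,4-dihydronaphthalen-1(2H)-ylidene]-2-(methoxymethyl)pyrrolidin-1-amine F14.
  - Two-phase hydrolysis with saturated aqueous oxalic acid returns 5.

**Step 10.**
- **What may go wrong:** The N–O bond or the β-silyl ester may suffer thermal damage during the long heating that the acceptor-substituted ring requires, so the rearrangement may stay incomplete at tolerable temperatures.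
- **Fallback, from 10 back to 12:** Cross-coupling replaces the sigmatropic shift.
  - Bromination with NBS in MeCN can only occur at the single free ortho position. It gives 2-(trimethylsilyl)ethyl 3-bromo-4-hydroxy-5-{(3R)-4-[methoxy(methyl)amino]-3-methyl-4-oxobutyl}benzoate F15.
  - Stille coupling with allyltributylstannane (Pd(PPh3)4, toluene, 100 °C) gives 12.

**Step 11.**
- **What may go wrong:** The double bond may migrate into conjugation with ring A through ruthenium hydrides. The allyl arene may homodimerise, and the catalyst may decay in the presence of the free phenol before the hindered trisubstituted olefin has formed.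
- **Fallback, from 12 back to 14:** The olefin is built by carbonyl olefination.
  - Lemieux–Johnson cleavage (OsO4 cat., NaIO4, 2,6-lutidine, dioxane/water) gives 2-(trimethylsilyl)ethyl 4-hydroxy-3-{(3R)-4-[methoxy(methyl)amino]-3-methyl-4-oxobutyl}-5-(2-oxoethyl)benzoate F16, which is in equilibrium with its cyclic hemiacetal.
  - Wittig reaction with the stabilised ylide 2-(triphenylphosphoranylidene)propanal in warm toluene should give the E enal 14.

## Further compounds

F1 | step 4 | 7-(benzyloxy)-4,5-dihydro-1-benzoxepin-2(3H)-one | O=C1CCCc2cc(OCc3ccccc3)ccc2O1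
F2 | step 4 | (R)-4-benzyl-3-{4-[5-(benzyloxy)-2-(tert-butyldimethylsilyloxy)phenyl]butanoyl}oxazolidin-2-one | O=C(CCCc1cc(OCc2ccccc2)ccc1O[Si](C)(C)C(C)(C)C)N1C(=O)OC[C@H]1Cc1ccccc1
F3 | step 4 | (R)-4-benzyl-3-{(2R)-4-[5-(benzyloxy)-2-(tert-butyldimethylsilyloxy)phenyl]-2-methylbutanoyl}oxazolidin-2-one | CC(C)(C)[Si](C)(C)Oc1ccc(OCc2ccccc2)cc1CC[C@@H](C)C(=O)N1C(=O)OC[C@H]1Cc1ccccc1
F4 | step 4 | (2R)-4-[5-(benzyloxy)-2-(tert-butyldimethylsilyloxy)phenyl]-N-methoxy-N,2-dimethylbutanamide | CC(C)(C)[Si](C)(C)Oc1ccc(OCc2ccccc2)cc1CC[C@@H](C)C(=O)N(C)OC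
F5 | step 4 | (2R)-4-[2-(tert-butyldimethylsilyloxy)-5-hydroxyphenyl]-N-methoxy-N,2-dimethylbutanamide | CC(C)(C)[Si](C)(C)Oc1ccc(O)cc1CC[C@@H](C)C(=O)N(C)OC
F6 | step 4 | 4-(tert-butyldimethylsilyloxy)-3-{(3R)-4-[methoxy(methyl)amino]-3-methyl-4-oxobutyl}phenyl trifluoromethanesulfonate | CC(C)(C)[Si](C)(C)Oc1ccc(OS(=O)(=O)C(F)(F)F)cc1CC[C@@H](C)C(=O)N(C)OC
F7 | step 15 | 2-(trimethylsilyl)ethyl 4-(tert-butyldimethylsilyloxy)-3-[(2E)-4-(tert-butyldimethylsilyloxy)-3-methylbut-2-en-1-yl]-5-{(3R)-4-[methoxy(methyl)amino]-3-methyl-4-oxobutyl}benzoate | C/C(=C\Cc1cc(C(=O)OCC[Si](C)(C)C)cc(CC[C@@H](C)C(=O)N(C)OC)c1O[Si](C)(C)C(C)(C)C)CO[Si](C)(C)C(C)(C)C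
F8 | step 15 | 2-(trimethylsilyl)ethyl 4-(tert-butyldimethylsilyloxy)-3-[(2E)-4-(tert-butyldimethylsilyloxy)-3-methylbut-2-en-1-yl]-5-[(3R)-3-methyl-4-oxobutyl]benzoate | C/C(=C\Cc1cc(C(=O)OCC[Si](C)(C)C)cc(CC[C@@H](C)C=O)c1O[Si](C)(C)C(C)(C)C)CO[Si](C)(C)C(C)(C)C
F9 | step 15 | 2-(trimethylsilyl)ethyl 4-(tert-butyldimethylsilyloxy)-3-[(2E)-4-(tert-butyldimethylsilyloxy)-3-methylbut-2-en-1-yl]-5-{(3R,5E)-4-hydroxy-3,7-dimethyl-7-[(triethylsilyl)oxy]oct-5-en-1-yl}benzoate (both carbinol epimers) | C/C(=C\Cc1cc(C(=O)OCC[Si](C)(C)C)cc(CC[C@@H](C)C(O)/C=C/C(C)(C)O[Si](CC)(CC)CC)c1O[Si](C)(C)C(C)(C)C)CO[Si](C)(C)C(C)(C)C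
F10 | step 15 | 2-(trimethylsilyl)ethyl 4-(tert-butyldimethylsilyloxy)-3-[(2E)-4-(tert-butyldimethylsilyloxy)-3-methylbut-2-en-1-yl]-5-{(3R,5E)-3,7-dimethyl-4-oxo-7-[(triethylsilyl)oxy]oct-5-en-1-yl}benzoate | C/C(=C\Cc1cc(C(=O)OCC[Si](C)(C)C)cc(CC[C@@H](C)C(=O)/C=C/C(C)(C)O[Si](CC)(CC)CC)c1O[Si](C)(C)C(C)(C)C)CO[Si](C)(C)C(C)(C)C
F11 | step 16 | 4-hydroxy-3-[(2E)-4-hydroxy-3-methylbut-2-en-1-yl]-5-{(3R)-4-[methoxy(methyl)amino]-3-methyl-4-oxobutyl}benzoic acid | C/C(=C\Cc1cc(C(=O)O)cc(CC[C@@H](C)C(=O)N(C)OC)c1O)CO
F12 | step 16 | 3-{(3R,5E)-3,7-dimethyl-4-oxo-7-[(triethylsilyl)oxy]oct-5-en-1-yl}-4-hydroxy-5-[(2E)-4-hydroxy-3-methylbut-2-en-1-yl]benzoic acid | C/C(=C\Cc1cc(C(=O)O)cc(CC[C@@H](C)C(=O)/C=C/C(C)(C)O[Si](CC)(CC)CC)c1O)CO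
F13 | step 3 | (S,E)-N-[6-(benzyloxy)-3,4-dihydronaphthalen-1(2H)-ylidene]-2-(methoxymethyl)pyrrolidin-1-amine | COC[C@@H]1CCCN1/N=C1\CCCc2cc(OCc3ccccc3)ccc21
F14 | step 3 | (S)-N-[(2R,E)-6-(benzyloxy)-2-methyl-3,4-dihydronaphthalen-1(2H)-ylidene]-2-(methoxymethyl)pyrrolidin-1-amine | COC[C@@H]1CCCN1/N=C1/c2ccc(OCc3ccccc3)cc2CC[C@H]1C
F15 | step 10 | 2-(trimethylsilyl)ethyl 3-bromo-4-hydroxy-5-{(3R)-4-[methoxy(methyl)amino]-3-methyl-4-oxobutyl}benzoate | C[Si](C)(C)CCOC(=O)c1cc(Br)c(O)c(CC[C@@H](C)C(=O)N(C)OC)c1
F16 | step 11 | 2-(trimethylsilyl)ethyl 4-hydroxy-3-{(3R)-4-[methoxy(methyl)amino]-3-methyl-4-oxobutyl}-5-(2-oxoethyl)benzoate | C[Si](C)(C)CCOC(=O)c1cc(CC=O)c(O)c(CC[C@@H](C)C(=O)N(C)OC)c1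
A1 | alternative 1 | methyl 4-iodo-3-[(E)-4-(tert-butyldimethylsilyloxy)-3-methylbut-2-en-1-yl]benzoate | C/C(=C\Cc1cc(C(=O)OC)ccc1I)CO[Si](C)(C)C(C)(C)C
A2 | alternative 1 | 1-{[(2R)-4-iodo-2-methylbutoxy]methyl}-4-methoxybenzene | ICC[C@@H](C)COCc1ccc(OC)cc1
A3 | alternative 1 | methyl 3-[(E)-4-(tert-butyldimethylsilyloxy)-3-methylbut-2-en-1-yl]-5-[(3R)-4-(4-methoxybenzyloxy)-3-methylbutyl]-4-(pinacolboryl)benzoate | C/C(=C\Cc1cc(C(=O)OC)cc(CC[C@@H](C)COCc2ccc(OC)cc2)c1B1OC(C)(C)C(C)(C)O1)CO[Si](C)(C)C(C)(C)C
A4 | alternative 2 | methyl 3-allyl-2-oxo-2H-pyran-5-carboxylate | O=C1OC=C(C(=O)OC)C=C1CC=C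
A5 | alternative 2 | triisopropyl{[(5R)-6-(4-methoxybenzyloxy)-5-methylhex-1-yn-1-yl]oxy}silane | CC(C)[Si](OC#CCC[C@@H](C)COCc1ccc(OC)cc1)(C(C)C)C(C)C
A6 | alternative 2 | methyl 3-allyl-5-[(3R)-4-(4-methoxybenzyloxy)-3-methylbutyl]-4-(triisopropylsilyloxy)benzoate | COC(=O)c1cc(CC=C)c(O[Si](C(C)C)(C(C)C)C(C)C)c(CC[C@@H](C)COCc2ccc(OC)cc2)c1
A7 | alternative 3 | (2E,10R)-1-(tert-butyldimethylsilyloxy)-11-(4-methoxybenzyloxy)-2,10-dimethylundec-2-en-6-one | C/C(=C\CCC(=O)CCC[C@@H](C)COCc1ccc(OC)cc1)CO[Si](C)(C)C(C)(C)C
A8 | alternative 3 | methyl 2-formyl-3-oxopropanoate | COC(=O)C(C=O)C=O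
A9 | alternative 3 | methyl 3-[(E)-4-(tert-butyldimethylsilyloxy)-3-methylbut-2-en-1-yl]-4-hydroxy-5-[(3R)-4-(4-methoxybenzyloxy)-3-methylbutyl]benzoate | C/C(=C\Cc1cc(C(=O)OC)cc(CC[C@@H](C)COCc2ccc(OC)cc2)c1O)CO[Si](C)(C)C(C)(C)C
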